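The numbers in the tables were generated by integration with constants of no real substance, and the scatter is random.

| flask | solid substrate | reagent | remark | time |
|---|---|---|---|---|
| dawn | 0.33 M | 1.3 equiv | the very flask that is asked about, followed so far |  |
| dusk | 0.49 M | 1.3 equiv | run made earlier |  |
| flask | 0.33 M | 1.30 equiv |  | 2.5 h |

| run | time / min | target / % | dissolved substrate / % |
|---|---|---|---|
| dawn | 10.0 | 2 | 3 |
| dawn | 20.0 | 7 | 2 |
| dawn | 25.0 | 7 | 2 |
| dawn | 40.0 | 10 | 2 |
| dawn | 50.0 | 14 | 3 |
| dusk | 12.0 | 4 | 0 |
| dusk | 25.0 | 6 | 1 |
| dusk | 40.0 | 8 | 1 |
| dusk | 50.0 | 10 | 0 |
| dusk | 60.0 | 14 | 3 |

(standard deviation of a reading: 1.5 percentage points)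

- amount of target at 2.5 h, in percent of the solid substrate charged
- concentration of dissolved substrate in solution at 2.5 h, in percent of saturation

- as a solid, counted per litre of solution: solid substrate
- on the list of suspects stand: solid substrate <-> dissolved substrate; dissolved substrate + reagent -> target; target <-> isomer of the product
- at the start none of the solid substrate is in solution
- dissolved substrate means what is dissolved; the solid is not counted in it

**The ratio.** I carry one ratio: time over target, from the last reading of the dawn run, which is this flask followed so far. It gives a charge time of 5.95 h, the time a straight target line needs to reach the whole charge. The asked 2.5 h is then 42.0% of a charge, and that is my estimate.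

**First doubt.** The line may bend. Target at that level takes 32.3% of the reagent's own charge. But dissolved substrate in the dawn run reads a flat 2% to 3%. A small pool between dissolving and reaction can keep the line straight while reagent falls. I keep the line.

**Second doubt.** Isomer of the product goes unread. If it takes as much as target, those two hold 84.0% of the charge. The last dawn reading of dissolved substrate brings that to 87.0%, less than the whole charge. So in this estimate solid remains at 2.5 h, and the estimate stands.

**Third doubt.** Dusk gives a charge time of 7.14 h, longer than dawn's by a factor of 1.20, against 1.48 in charge. With this scatter I cannot tell whether it grows with the charge.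

**The forecast.** It gives 33% (26% to 39%) and 95% of saturation (78% to 100%), since the dissolved substrate “looks capped by solubility”. My target stands higher. The readings show me no saturation level, so I give no figure.

**The result.** The flask gives 41.2% target. Its dissolved substrate stands at 40.0% of saturation.

    solid substrate ⇌ dissolved substrate, rate k1*(cs1 - [dissolved substrate]) while solid is left; crystals form when [dissolved substrate] > cs1 (solubility = 44.0 mM, k = 0.0599 min⁻¹)
    dissolved substrate + reagent → target (k = 0.519 M⁻¹ min⁻¹)
    target ⇌ isomer of the product (K = 0.970, k = 0.372 min⁻¹)

**What ran.** Up to 2.5 h, 85.9% of the charge dissolved, leaving 14.1% solid, while dissolved substrate sat in a quasi-steady state, made 1.06 times as fast as used at the end. Target and isomer of the product ran side by side, 41.2% against 39.4%, with a relaxation half-life of that step alone of 0.917 min, short against the run. The flask's charge time comes to 6.07 h. Scaled with the charge, mine predicts 16.7% target for the neighbour flask at 0.83 M, which gives 21.3%.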